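All runs stem from a simulated flask from invented constants; the scatter is artificial.

How much target stands after 4.0 h as the coupling partner climbs from 60.0 mM to 1200 mM over the same substrate charge? Substrate and coupling partner give intermediate and released group, intermediate gives target, and target with more partner gives the over-reaction product.

| setting | south | east | north-west | red | grey | amber | green | teal |
|---|---|---|---|---|---|---|---|---|
| substrate | 46 mM | 46 mM | 46 mM | 46 mM | 46 mM | 46 mM | 46 mM | 46 mM |
| coupling partner | 74 mM | 280 mM | 1400 mM | 60.0 mM | 150 mM | 300 mM | 600 mM | 1200 mM |
| remark | run made earlier | run made earlier | run made earlier |  |  |  |  |  |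
| time |  |  |  | 4.0 h | 4.0 h | 4.0 h | 4.0 h | 4.0 h |

| run | time / h | target / % | substrate / % |
|---|---|---|---|
| south | 0.250 | 2.4 | 91.5 |
| south | 0.667 | 10.3 | 79.4 |
| south | 1.33 | 24.5 | 64.8 |
| south | 2.00 | 37.7 | 53.8 |
| south | 3.00 | 50.3 | 41.7 |
| east | 0.500 | 20.3 | 51.2 |
| east | 1.00 | 47.5 | 27.3 |
| east | 1.50 | 64.9 | 15.0 |
| east | 2.50 | 76.9 | 4.5 |
| east | 3.00 | 76.8 | 2.6 |
| north-west | 0.500 | 46.0 | 3.7 |
| north-west | 1.00 | 59.9 | 0.3 |
| north-west | 1.50 | 52.9 | 0 |
| north-west | 2.50 | 32.2 | 0.1 |
| north-west | 3.00 | 23.7 | 0 |

(standard deviation of a reading: 0.3 percentage points)

* amount of target at the end, in percent of the substrate charged for red, grey, amber, green, teal, in this order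
* how the row runs (falls all the way / falls, then rises / rises, then falls / rises all the way / hardly changes)

- steps thought possible: substrate + coupling partner -> intermediate + released group; intermediate -> target; coupling partner + target -> over-reaction product
- "hardly changes" means that all values lie within two and a half points (for a concentration: within two and a half percent of the largest)

I ask of each constant in turn how well it must be known. Let α be the constant of the opening step per unit of partner. In the east run substrate falls from 51.2 % to 15.0 % between 0.500 h and 1.50 h, and dividing that decay by the average partner present gives α = 4.93 M⁻¹ h⁻¹. Substrate's half-life is then 0.117 h in teal, much shorter than the time asked, so an error in α barely shifts teal. In red, at the partner charged, it is 2.35 h, longer, so an error in α reaches red more than teal.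

Let β be the constant of intermediate to target. The east run's target gain between 0.500 h and 1.00 h, divided by the average gap left by substrate and target, which I take as intermediate, gives β = 2.03 h⁻¹. That is a half-life of 0.342 h, shorter than the time asked, so a rough value serves.

Last comes the loss constant. With partner in excess, target decays pseudo-first-order, and the north-west tail from 32.2 % to 23.7 % gives 0.613 h⁻¹. Dividing by the charge gives 0.438 M⁻¹ h⁻¹ as a first answer. Going round once more, I count the partner already used by both steps, which leaves 1.32 M. So κ, the first-order loss of target per unit of partner present, is 0.464 M⁻¹ h⁻¹. In teal κ times partner times time makes 2.06, and a relative error in κ comes out multiplied by roughly that in the target.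

Target's loss half-life is 24.9 h in red, longer than the time asked, but 1.24 h in teal, shorter. With red's substrate half-life of 2.35 h beside these, I expect the row to rise, then fall. Counting the loss from the mean delay of the two earlier steps, I reckon teal at 18.0 %.

The forecast gives 50 %, 76 %, 71 %, 44 %, 18 %, rises, then falls, and says of amber “conversion is complete and target is past its peak”.

The flask gives 52.2 %, 77.3 %, 71.2 %, 45.6 %, 17.9 %: rises, then falls.

    substrate + coupling partner → intermediate + released group (k = 5.00 M⁻¹ h⁻¹)
    intermediate → target (k = 2.20 h⁻¹)
    coupling partner + target → over-reaction product (k = 0.460 M⁻¹ h⁻¹)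

In red, with partner as charged, the over-reaction step alone gives target a half-life of 25 h, long against the 4.0 h of the run. At the partner standing in teal, 93.0 % of its charge, κ gives a half-life of 1.34 h, and teal's target goes from 47.9 % at 2.00 h to 17.9 % at 4.00 h. The same reckoning for green gives 47.4 %, and green stands at 45.6 %.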